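From 1.0 M of substrate and 20 mM of free catalyst, I want the amount of target each flask holds at the end.

    substrate → uncatalysed product (k1 = 0.0278 s⁻¹, Ea1 = 76.0 kJ mol⁻¹)
    free catalyst + other conformer → free catalyst + isomer of the product (k2 = 0.651 M⁻¹ s⁻¹, Ea2 = 48.0 kJ mol⁻¹)
    2 free catalyst → spent catalyst (k3 = 0.870 M⁻¹ s⁻¹, Ea3 = 42.0 kJ mol⁻¹)
    substrate ⇌ other conformer (K4 = 1.05, k4 = 0.00431 s⁻¹, Ea4 = 79.0 kJ mol⁻¹, ΔH4 = 2.00 kJ mol⁻¹)
    substrate + free catalyst → free catalyst + target (k5 = 0.671 M⁻¹ s⁻¹, Ea5 = 48.0 kJ mol⁻¹)
    (constants at 25 °C)

| setting | birch | cedar | elm |
|---|---|---|---|
| substrate | 1.0 M | 1.0 M | 1.0 M |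
| free catalyst | 20 mM | 20 mM | 20 mM |
| temperature | 45 °C | 65 °C | 25 °C |
| time | 1.5 min | 1.5 min | 1.5 min |

- where a step has two of a species, its rate is k times that concentration squared, and two are used at each turn
- the list of constants is for 25 °C, to be carried to other temperatures by the activation energies and enthalpies
- in a conversion other conformer counts as not yet reacted

- the flask that comes out highest in amount of target, in percent of the substrate charged, or "all alike" when all lie within 1.5 percentage points (birch / cedar / elm / all alike)
- target at the end, in percent of the substrate charged, birch
- target at the end, in percent of the substrate charged, cedar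
- target at the end, in percent of the substrate charged, elm

The substrate has two main exits: the background step, constant kb, to uncatalysed product, and the catalysed step, whose pseudo-first-order constant is kc[free catalyst]. Their ratio, ρ = kc[free catalyst]/kb, is a selectivity factor, and target's share is ρ/(1 + ρ). I leave the conformer step out of this sum because at 25 °C its constant is smaller than the background one.

Two extreme flasks can be done in the head. If free catalyst never dies, elm gives 32.6% target; if it dies at once, elm gives no target. The real elm lies between, because the substrate lifetime from the first extreme, 24.3 s, is shorter than the first half-life of free catalyst, 28.7 s, but not by much. So I put that lifetime back and go round once more, with kd the constant of catalyst death: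

τ = 1/(kb + kc[free catalyst]start)

[free catalyst]τ = [free catalyst]start/(1 + 2kd[free catalyst]start τ)

ρ = kc[free catalyst]τ/kb

For elm, this gives ρ = 0.262, the selectivity factor at the catalyst level one substrate lifetime in. Carrying the constants by their activation energies, I get:

birch: τ = 4.23 s, ρ = 0.166, target 14.3%

cedar: τ = 0.849 s, ρ = 0.104, target 9.43%

elm: target 20.7%

The run is longer than each of these lifetimes, so I let the race finish. My pick for the highest target is elm, whose ρ is greater than the other two.

The forecast gives 13.7% for birch, 8.6% for cedar and 20.4% for elm, and names elm, holding that “heating shifts selectivity away from target and the coolest flask wins”.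

The simulation gives 13.8% for birch, 8.93% for cedar and 20.4% for elm, so elm comes out highest.

The largest single effect of heat lies in the background step, whose activation energy exceeds the catalysed step's: with temperature's effect on that path taken away, target in cedar minus target in elm moves from −11 percentage points to 20 points. Elm's ρ of 0.262 is reckoned for one moment, one lifetime in; the ratio of target to uncatalysed product standing in elm at the end is 0.303. For a neighbour of elm charged with 0.080 M of free catalyst, I reckon 29.5 mM of it after one lifetime, so ρ = 0.713 and the share is 41.6%; that flask ends at 39.2% target.

The rate constants are assumed; the result is computed.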